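All runs come from a simulation for substances that don't exist; the scatter is artificial.

South holds 3.00 M of reagent against 1.05 M in south-east; does that change the intermediate left at the end?

| flask | substrate | reagent | catalyst | temperature | remark | time |
|---|---|---|---|---|---|---|
| winter | 1 M | 1.2 M | 0.84 mM | 25 °C | run made earlier |  |
| autumn | 1 M | 1.7 M | 0.84 mM | 40 °C | run made earlier |  |
| south-east | 1.0 M | 1.05 M | 0.84 mM | 40 °C |  | 2.5 min |
| south | 1.0 M | 3.00 M | 0.84 mM | 40 °C |  | 2.5 min |

| run | time / min | intermediate / % | product / % |
|---|---|---|---|
| winter | 0.417 | 28.0 | 3.0 |
| winter | 1.00 | 47.7 | 11.1 |
| winter | 2.00 | 55.1 | 29.3 |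
| winter | 5.00 | 37.0 | 63.2 |
| autumn | 0.667 | 46.8 | 31.3 |
| autumn | 1.33 | 35.0 | 60.8 |
| autumn | 2.00 | 22.7 | 76.6 |
| autumn | 2.50 | 15.8 | 84.3 |

(readings scatter by 0.5 percentage points)

* the winner by amount of intermediate, in percent of the substrate charged; "neither" if no more than 2 percentage points parts them (south-east / south / neither)
* how much intermediate is there at the end, in percent of the substrate charged: south-east
* how much intermediate is there at the end, in percent of the substrate charged: south

- a reading or a percentage of product counts all its forms, free or not

Two chemists dispute this in powers of ten, and both start from the tail of the autumn run, where the substrate, taken by difference from the readings, stands at 0.700% at 2.00 min. Between 2.00 min and 2.50 min the autumn run reads d = 0.315 min⁻¹, the decade rate, the powers of ten the intermediate loses per minute. The substrate's decade rate in the autumn run reads a = 1.04 min⁻¹.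

The first chemist treats d as a fixed property of the intermediate, a first-order loss regardless of reagent. The consecutive first-order expression then gives 23.1% in both flasks at 2.5 min, so the verdict is neither.

The second chemist, whose reckoning I give as my own, takes d as proportional to reagent, which stood near R = 0.895 M in that tail if each product costs one reagent. In south, the same expression with R at the surplus 2.00 M gives 4.64%, and with R midway between surplus and charge it gives 2.50%. In south-east, R held at the full charge gives 18.2%, an estimate higher than south's upper figure, so this reckoning names south-east.

The forecast sides with the second chemist: south-east wins, with 34% in south-east and 3% in south, on the ground “So reagent seems consumed only in the second step”. Its south-east figure differs from my 18.2%, being higher; mine held R at the full charge.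

The flasks give 34.6% in south-east and 3.26% in south, so south-east wins.

    substrate + catalyst → catalyst + intermediate (k = 45.0 M⁻¹ s⁻¹, Ea = 48.0 kJ mol⁻¹)
    reagent + catalyst + intermediate → catalyst + product (k = 17.0 M⁻² s⁻¹, Ea = 49.0 kJ mol⁻¹)
    crystals ⇌ product, rate k3*(cs3 - [product]) while solid is left; crystals form when [product] > cs3 (solubility = 0.660 M, k = 1.90 s⁻¹)
    (constants at 40 °C)

At the end, d scaled to the reagent present is 0.141 min⁻¹ in south-east and 0.717 min⁻¹ in south. The first chemist's first-order loss, with a constant of its own, suits the second half of south (the pseudo-first-order case), where reagent moves from 74.8% at 1.25 min to 67.9% of its charge at 2.50 min, against 60.3% to 38.1% in south-east. A flask like south with 2.1 × 10⁻⁴ M of catalyst has a quarter of the catalyst, and a and d scale with it. With reagent taken midway between its charge and the 85.9% of it left in that flask at the end, 2.79 M, d becomes 0.245 min⁻¹ and the reckoning gives 34.9%; that flask holds 33.5% of intermediate at the end.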